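**Plan**

- Numbering: ring A is the benzo ring, ring B the furan ring (O1, C2, C3, C3a, C7a), ring C the 2-aryl group. The target has no stereocentre, so none has to be set.
- Feature: the formyl carbon sits on C3, and C3 is separated from the ring oxygen O1 only by C2. A one-carbon unit parked on O1 as its methoxymethyl acetal can therefore be shifted to C3 in the same event that closes ring B.
- Retrosynthesis: CHO is taken back to CH2OMe. Then O1–C2 and C3–CH2OMe are cut together (retro-carboalkoxylation) to a diaryl alkyne with an ortho OCH2OMe group. The C3a–C(sp) bond is cut next (Sonogashira), and the alkyne is traced to an aryl aldehyde.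
- Forward: the ring A piece (iodination, MOM ether, silyl ether) and the ring C acetylene (benzylation, one-carbon homologation) are made separately and joined. Ring B closes last, in step 7. Oxidation to the aldehyde and one global deprotection finish the route.

Key step: step 7

Assumption: all four starting materials (the two phenols, the chloromethyl ether and the diazophosphonate) are purchasable. The chain hydroxyl is carried as a tert-butyldimethylsilyl ether instead of an ester so that it is released in the final operation without a separate step.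

**Route**

Step 1
Reactants: 1 dihydroconiferyl alcohol
Product: 2 4-(3-hydroxypropyl)-2-iodo-6-methoxyphenol
Conditions: I2, NaHCO3, THF/H2O, 0 °C → rt
Reagents that add atoms: iodine, [I][I]
Why: Electrophilic aromatic iodination through the phenoxide, whose para position is blocked by the side chain and whose single free ortho position is the most nucleophilic site (the same selectivity by which vanillin gives 5-iodovanillin).

Step 2
Reactants: 2 4-(3-hydroxypropyl)-2-iodo-6-methoxyphenol; 3 chloromethyl methyl ether
Product: 4 3-[3-iodo-5-methoxy-4-(methoxymethoxy)phenyl]propan-1-ol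
Conditions: MOMCl (1.1 equiv), K2CO3, acetone, 0 °C → rt
Reagents that add atoms: chloromethyl methyl ether, COCCl
Why: Williamson-type O-alkylation in which carbonate deprotonates only the phenol (about six pKa units more acidic than the primary alcohol), so the phenoxide is methoxymethylated chemoselectively.

Step 3
Reactants: 4 3-[3-iodo-5-methoxy-4-(methoxymethoxy)phenyl]propan-1-ol
Product: 5 tert-butyl{3-[3-iodo-5-methoxy-4-(methoxymethoxy)phenyl]propoxy}dimethylsilane
Conditions: TBSCl, imidazole, DMF, rt
Reagents that add atoms: tert-butyldimethylsilyl chloride, CC(C)(C)[Si](C)(C)Cl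
Why: Standard imidazole-promoted silylation of the remaining primary alcohol, which keeps that hydroxyl from intercepting the methoxymethyl cation in step 7.

Step 4
Reactants: 6 5-hydroxyvanillin
Product: 7 3,4-bis(benzyloxy)-5-methoxybenzaldehyde
Conditions: BnBr (2.3 equiv), K2CO3, DMF, 60 °C
Reagents that add atoms: benzyl bromide, BrCc1ccccc1
Why: Double Williamson etherification of the catechol, giving benzyl ethers that tolerate base, the cross-coupling, platinum and DDQ and that keep ring C electron-rich.

Step 5
Reactants: 7 3,4-bis(benzyloxy)-5-methoxybenzaldehyde; 8 dimethyl (1-diazo-2-oxopropyl)phosphonate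
Product: 9 1,2-bis(benzyloxy)-5-ethynyl-3-methoxybenzene
Conditions: K2CO3, MeOH, rt
Reagents that add atoms: dimethyl (1-diazo-2-oxopropyl)phosphonate, COP(=O)(OC)C(=[N+]=[N-])C(C)=O
Why: Seyferth–Gilbert homologation in the Ohira–Bestmann variant, in which methoxide deacetylates 8 to the diazomethylphosphonate anion that converts the non-enolisable aryl aldehyde into the terminal alkyne with loss of dimethyl phosphate and N2.

Step 6
Reactants: 5 tert-butyl{3-[3-iodo-5-methoxy-4-(methoxymethoxy)phenyl]propoxy}dimethylsilane; 9 1,2-bis(benzyloxy)-5-ethynyl-3-methoxybenzene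
Product: 10 tert-butyl[3-(3-{[3,4-bis(benzyloxy)-5-methoxyphenyl]ethynyl}-5-methoxy-4-(methoxymethoxy)phenyl)propoxy]dimethylsilane
Conditions: Pd(PPh3)2Cl2 (cat.), CuI (cat.), Et3N, THF, degassed, rt → 50 °C
Reagents that add atoms: none
Why: Sonogashira coupling of an aryl iodide with a terminal arylacetylene under zerovalent palladium and CuI catalysis, to which the acetal, silyl and benzyl ethers are inert.

Step 7
Reactants: 10 tert-butyl[3-(3-{[3,4-bis(benzyloxy)-5-methoxyphenyl]ethynyl}-5-methoxy-4-(methoxymethoxy)phenyl)propoxy]dimethylsilane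
Product: 11 2-[3,4-bis(benzyloxy)-5-methoxyphenyl]-5-{3-[(tert-butyldimethylsilyl)oxy]propyl}-7-methoxy-3-(methoxymethyl)benzofuran
Conditions: PtCl2 (5 mol%), 1,5-cyclooctadiene (20 mol%), toluene, anhydrous, 60 °C
Reagents that add atoms: none
Why: PtCl2 (divalent platinum, kept soluble and moderated by the diene) binds the alkyne of 10, the MOM-bearing oxygen adds anti to the alkyne carbon that carries ring C, and a platinum-bound zwitterion results with an oxonium ion at O1 and a C3–Pt bond. The oxonium ion gives up its stabilised methoxymethyl cation, which the nucleophilic C3–Pt carbon captures inside the ion pair, so that O1–C2 and C3–CH2OMe form in one catalytic turnover and 10 is isomerised to 11 with every atom retained. The closest known reaction type is the platinum-catalysed carboalkoxylation of ortho-alkynylphenyl acetals and alkoxymethyl ethers to 3-(alkoxyalkyl)benzofurans. Ring B closes 5-endo-dig, the only mode the ortho geometry allows, and no stereocentre is formed. The step needs carbon transfer to beat protodemetallation to the C3-unsubstituted benzofuran, which anhydrous acid-free conditions, the olefin additive and the closeness of the cation to the C3–Pt carbon should secure. Chemoselectivity rests on the substrate: only the acetal oxygen is ortho to the alkyne, ring C has no ortho oxygen so its benzyl ethers cannot engage, and the silyl ether masks the one hydroxyl that could trap the cation.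

Step 8
Reactants: 11 2-[3,4-bis(benzyloxy)-5-methoxyphenyl]-5-{3-[(tert-butyldimethylsilyl)oxy]propyl}-7-methoxy-3-(methoxymethyl)benzofuran
Product: 13 2-[3,4-bis(benzyloxy)-5-methoxyphenyl]-5-{3-[(tert-butyldimethylsilyl)oxy]propyl}-7-methoxybenzofuran-3-carbaldehyde, via methyl hemiacetal 12 (not isolated)
Conditions: DDQ (1.3 equiv), CH2Cl2/pH 7 aq. buffer (10:1), 0 °C → rt
Reagents that add atoms: water, O
Why: Oxidative cleavage of a benzylic-type methyl ether by DDQ, in which hydride is abstracted from the C3 methylene (the resulting cation is stabilised by the methoxy oxygen and by O1 through C2=C3, as in a p-methoxybenzyl ether), water adds to give hemiacetal 12, and loss of methanol leaves an electron-poor aldehyde that resists further oxidation.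

Step 9
Reactants: 13 2-[3,4-bis(benzyloxy)-5-methoxyphenyl]-5-{3-[(tert-butyldimethylsilyl)oxy]propyl}-7-methoxybenzofuran-3-carbaldehyde
Product: 15 Mururin C, via catechol silyl ether 14 (not isolated)
Conditions: BCl3, C6HMe5, CH2Cl2, −78 °C; then MeOH, −78 °C → rt; aq. work-up
Reagents that add atoms: none
Why: Lewis-acid debenzylation of the two aryl benzyl ethers with BCl3 at low temperature, with pentamethylbenzene trapping the benzyl cation by Friedel–Crafts alkylation so that the electron-rich rings, the aryl methyl ethers and the aldehyde are spared; the methanol quench frees catechol 14 from boron and the HCl it generates solvolyses the primary silyl ether.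

**Compound list**

1 | dihydroconiferyl alcohol, 4-(3-hydroxypropyl)-2-methoxyphenol | COc1cc(CCCO)ccc1O | starting material
2 | 4-(3-hydroxypropyl)-2-iodo-6-methoxyphenol | COc1cc(CCCO)cc(I)c1O | intermediate
3 | chloromethyl methyl ether | COCCl | starting material
4 | 3-[3-iodo-5-methoxy-4-(methoxymethoxy)phenyl]propan-1-ol | COCOc1c(I)cc(CCCO)cc1OC | intermediate
5 | tert-butyl{3-[3-iodo-5-methoxy-4-(methoxymethoxy)phenyl]propoxy}dimethylsilane | COCOc1c(I)cc(CCCO[Si](C)(C)C(C)(C)C)cc1OC | intermediate
6 | 5-hydroxyvanillin, 3,4-dihydroxy-5-methoxybenzaldehyde | COc1cc(C=O)cc(O)c1O | starting material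
7 | 3,4-bis(benzyloxy)-5-methoxybenzaldehyde | COc1cc(C=O)cc(OCc2ccccc2)c1OCc1ccccc1 | intermediate
8 | dimethyl (1-diazo-2-oxopropyl)phosphonate (Ohira–Bestmann reagent) | COP(=O)(OC)C(=[N+]=[N-])C(C)=O | starting material
9 | 1,2-bis(benzyloxy)-5-ethynyl-3-methoxybenzene | C#Cc1cc(OC)c(OCc2ccccc2)c(OCc2ccccc2)c1 | intermediate
10 | tert-butyl[3-(3-{[3,4-bis(benzyloxy)-5-methoxyphenyl]ethynyl}-5-methoxy-4-(methoxymethoxy)phenyl)propoxy]dimethylsilane | COCOc1c(OC)cc(CCCO[Si](C)(C)C(C)(C)C)cc1C#Cc1cc(OC)c(OCc2ccccc2)c(OCc2ccccc2)c1 | intermediate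
11 | 2-[3,4-bis(benzyloxy)-5-methoxyphenyl]-5-{3-[(tert-butyldimethylsilyl)oxy]propyl}-7-methoxy-3-(methoxymethyl)benzofuran | COCc1c(-c2cc(OC)c(OCc3ccccc3)c(OCc3ccccc3)c2)oc2c(OC)cc(CCCO[Si](C)(C)C(C)(C)C)cc12 | intermediate
12 | {2-[3,4-bis(benzyloxy)-5-methoxyphenyl]-5-{3-[(tert-butyldimethylsilyl)oxy]propyl}-7-methoxybenzofuran-3-yl}(methoxy)methanol (methyl hemiacetal, racemic) | COC(O)c1c(-c2cc(OC)c(OCc3ccccc3)c(OCc3ccccc3)c2)oc2c(OC)cc(CCCO[Si](C)(C)C(C)(C)C)cc12 | intermediate
13 | 2-[3,4-bis(benzyloxy)-5-methoxyphenyl]-5-{3-[(tert-butyldimethylsilyl)oxy]propyl}-7-methoxybenzofuran-3-carbaldehyde | O=Cc1c(-c2cc(OC)c(OCc3ccccc3)c(OCc3ccccc3)c2)oc2c(OC)cc(CCCO[Si](C)(C)C(C)(C)C)cc12 | intermediate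
14 | 5-{3-[(tert-butyldimethylsilyl)oxy]propyl}-2-(3,4-dihydroxy-5-methoxyphenyl)-7-methoxybenzofuran-3-carbaldehyde | COc1cc(-c2oc3c(OC)cc(CCCO[Si](C)(C)C(C)(C)C)cc3c2C=O)cc(O)c1O | intermediate
15 | Mururin C, 2-(3,4-dihydroxy-5-methoxyphenyl)-5-(3-hydroxypropyl)-7-methoxybenzofuran-3-carbaldehyde | COc1cc(-c2oc3c(OC)cc(CCCO)cc3c2C=O)cc(O)c1O | target

**Step count and risks**

Total steps: 9. Longest linear sequence: 7 (steps 1, 2, 3, 6, 7, 8, 9); the ring C branch (steps 4, 5) joins at step 6.

Steps most likely to fail:

Step 7. The C3–Pt bond may be protonated by adventitious acid or water, or the methoxymethyl cation may escape the ion pair, so that ring B closes without the C3 carbon. The fallback sets out from 10 and comes back to the route at 15. Methanolic HCl (MeOH/THF, rt) removes the MOM and silyl groups to give 2-{[3,4-bis(benzyloxy)-5-methoxyphenyl]ethynyl}-4-(3-hydroxypropyl)-6-methoxyphenol F1. Oxidative cyclisation–methoxycarbonylation under divalent palladium catalysis (PdCl2 cat., CuCl2, NaOAc, CO 1 atm, MeOH, rt) is a known way from ortho-alkynylphenols to benzofuran-3-carboxylates and again forms O1–C2 and the C3–carbon bond in one event; it should give methyl 2-[3,4-bis(benzyloxy)-5-methoxyphenyl]-5-(3-hydroxypropyl)-7-methoxybenzofuran-3-carboxylate F2. Reduction with i-Bu2AlH (CH2Cl2, −78 → 0 °C) should give 3-{2-[3,4-bis(benzyloxy)-5-methoxyphenyl]-3-(hydroxymethyl)-7-methoxybenzofuran-5-yl}propan-1-ol F3. MnO2 (CH2Cl2, rt) oxidises only the activated benzofuran-3-ylmethanol and should give 2-[3,4-bis(benzyloxy)-5-methoxyphenyl]-5-(3-hydroxypropyl)-7-methoxybenzofuran-3-carbaldehyde F4. BCl3 and pentamethylbenzene (CH2Cl2, −78 °C, MeOH quench) then cleave the two benzyl ethers to give 15.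

Step 8. Hydride abstraction by the quinone may not stay confined to the C3 methylene (the benzylic position of the propyl chain and the benzyl ethers are further sites), charge-transfer complexation of the electron-rich benzofuran may stall the reaction, or the acidic hydroquinone may strip the silyl ether. The fallback sets out from 10, comes back at 13 and needs no oxidation. Iodine (I2, NaHCO3, CH2Cl2, rt) triggers the same 5-endo-dig closure, the acetal group leaving from oxygen (iodocyclisation of ortho-alkynylaryl ethers, known for methyl ethers and acetal-type ethers), to give 2-[3,4-bis(benzyloxy)-5-methoxyphenyl]-5-{3-[(tert-butyldimethylsilyl)oxy]propyl}-3-iodo-7-methoxybenzofuran F5. Iodine–magnesium exchange (i-PrMgCl·LiCl, THF, −20 °C) followed by DMF and aqueous NH4Cl brings the C3 carbon in at the aldehyde level and should give 13.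

Step 9. Benzyl cations may escape the scavenger and alkylate the electron-rich rings, boron held by the new catechol may attack the neighbouring aryl methyl ether if the mixture warms, or the aldehyde may stay masked as an acetal after the acidic methanol stage. The fallback sets out from 13 and comes back at 15, passing through 14, which is now isolated. Hydrogenolysis (H2 1 atm, Pd/C, EtOAc, rt) should cleave both benzyl ethers to give 14; the 3-formyl group is a vinylogous formate and is expected to be reduced much more slowly than the O-benzyl bonds are cleaved. HF·pyridine (THF, 0 °C) then removes the silyl ether to give 15, with no cationic intermediate and no Lewis acid involved.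

**Further compounds**

F1 | step 7 | 2-{[3,4-bis(benzyloxy)-5-methoxyphenyl]ethynyl}-4-(3-hydroxypropyl)-6-methoxyphenol | COc1cc(CCCO)cc(C#Cc2cc(OC)c(OCc3ccccc3)c(OCc3ccccc3)c2)c1O
F2 | step 7 | methyl 2-[3,4-bis(benzyloxy)-5-methoxyphenyl]-5-(3-hydroxypropyl)-7-methoxybenzofuran-3-carboxylate | COC(=O)c1c(-c2cc(OC)c(OCc3ccccc3)c(OCc3ccccc3)c2)oc2c(OC)cc(CCCO)cc12
F3 | step 7 | 3-{2-[3,4-bis(benzyloxy)-5-methoxyphenyl]-3-(hydroxymethyl)-7-methoxybenzofuran-5-yl}propan-1-ol | OCc1c(-c2cc(OC)c(OCc3ccccc3)c(OCc3ccccc3)c2)oc2c(OC)cc(CCCO)cc12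
F4 | step 7 | 2-[3,4-bis(benzyloxy)-5-methoxyphenyl]-5-(3-hydroxypropyl)-7-methoxybenzofuran-3-carbaldehyde | O=Cc1c(-c2cc(OC)c(OCc3ccccc3)c(OCc3ccccc3)c2)oc2c(OC)cc(CCCO)cc12
F5 | step 8 | 2-[3,4-bis(benzyloxy)-5-methoxyphenyl]-5-{3-[(tert-butyldimethylsilyl)oxy]propyl}-3-iodo-7-methoxybenzofuran | Ic1c(-c2cc(OC)c(OCc3ccccc3)c(OCc3ccccc3)c2)oc2c(OC)cc(CCCO[Si](C)(C)C(C)(C)C)cc12
F0 | step 9 | none | none
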